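Slowness is my first worry with these charges, and the readings dismiss it here. Wednesday's complex with one exchanged reads 48% at 1.33 min and 48% at 15.0 min. Friday's climbs from 19% at 2.00 min, but reads 27% at 10.0 min and 27% at 15.0 min. More time late in these runs changes nothing I can see, so I read the plateaus as thermodynamic control.

all flasks: starting complex 0.0020 M

| charge | incoming ligand | protic impurity | remark | time |
|---|---|---|---|---|
| Friday's | 0.80 mM | 0.10 mM | run made earlier |  |
| Wednesday's | 4.6 mM | 0.10 mM | run made earlier |  |
| eta | 5.00 mM | 0.100 mM |  | 15 min |
| theta | 1.00 mM | 0.100 mM |  | 15 min |
| alpha | 6.00 mM | 0.100 mM |  | 15 min |

- Friday's (time / min: complex with one exchanged / %, complex with two exchanged / %): 2.00: 19, 0; 4.00: 24, 0; 6.00: 28, 3; 8.00: 26, 2; 10.0: 27, 2; 12.0: 27, 1; 15.0: 27, 0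
- Wednesday's (time / min: complex with one exchanged / %, complex with two exchanged / %): 1.33: 48, 17; 2.00: 49, 12; 3.00: 51, 14; 4.00: 48, 17; 6.00: 46, 14; 10.0: 48, 14; 15.0: 48, 17

(standard deviation of a reading: 2 percentage points)



- which of these holds the largest part of the starting complex at the end of eta (complex with one exchanged / starting complex / complex with two exchanged)
- which of these holds the largest part of the starting complex at the end of theta (complex with one exchanged / starting complex / complex with two exchanged)
- which of these holds the largest part of the starting complex at the end of alpha (complex with one exchanged / starting complex / complex with two exchanged)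
- final complex with one exchanged in eta, as a percentage of the starting complex charged

I write m and d for the fractions of charged complex with one and two exchanged. I assume each exchange releases one leaving ligand, so l counts one per m and two per d. I also assume the impurity destroys its own amount of incoming ligand, which leaves u usable equivalents and x = u − l free. On a plateau I take the second exchange to run equally fast both ways, so dividing one rate by the other removes time and leaves the balance number B = d·l/(m·x), an apparent equilibrium constant in seen forms.

Wednesday's means are m = 48.3% and d = 15.0%. With u = 2.25, they give B = 0.166. Friday's d readings, none above 3%, are about the size of the scatter of 2 percentage points, so I leave them out.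

In this reckoning the remaining settings act through u. The complex charge enters as a ratio. The impurity costs 0.0500 equivalents, less than eta's u of 2.45. Eta's ligand charge lies just above Wednesday's, so I keep m near 48.3%, and B then gives d = 16.3%. By this count, theta's u of 0.450 leaves at least 55.0% unexchanged, so I call starting complex there, and one-exchanged in eta and alpha.

The forecast, holding that “both earlier runs are at equilibrium, not kinetically limited”, names complex with one exchanged for eta, starting complex for theta and complex with one exchanged for alpha, with 49% in eta.

The flask gives complex with one exchanged for eta, starting complex for theta and complex with one exchanged for alpha, with 48.5% in eta.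

    starting complex + incoming ligand ⇌ leaving ligand + complex with one exchanged (K = 4.01, k = 15.2 L mol⁻¹ s⁻¹)
    complex with one exchanged + incoming ligand ⇌ leaving ligand + complex with two exchanged (K = 0.268, k = 21.2 L mol⁻¹ s⁻¹)
    protic impurity + incoming ligand → quenched reagent (k = 169 L mol⁻¹ s⁻¹)
    complex with two exchanged ⇌ isomer of the product (K = 1.10, k = 0.0115 s⁻¹)
    starting complex ⇌ dormant form (K = 0.880, k = 0.0389 s⁻¹)

In eta, half of the first exchange's turnover up to the asked time was done by 0.159 min, and one-exchanged stands at 48.6% at 7.50 min and 48.5% at 150 min, with 53% of the ligand charge free and impurity at 0%. Beside 10.3% starting complex, eta holds 9.07% dormant form and 16.8% isomer of the product, so B is a working figure in seen forms; with eta's m it gives d = 16.3%, against 15.3%.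

In a neighbouring flask, eta's recipe with 0.0013 M of incoming ligand, u is 0.600, and its m of 35.5% gives d = 2.74%. The flask computes 2.69%.

All runs were generated by integration on assumed constants; noise was put on by code.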